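## Structural features

The target joins two C15 eudesmane-type units through a spiro 3,4-dihydro-2H-pyran. The unprimed unit is the intact alantolactone skeleton: cyclohexane ring A, cyclohexene ring B with C5=C6, and a cis-fused γ-lactone. The primed unit is a cis-fused decalin with an exocyclic C4'=C15' methylene. The pyran ring is made of O, the spiro carbon C11 (also the α-carbon of the lactone), C13, C12', C11' and C13', and its enol ether C11'=C13'–O carries the decalin through the C7'–C11' bond. In the unprimed half C4, C10, C8, C7 and the fully substituted C11 are stereogenic, C11 stands next to C7 and C7 next to C8, and the pyran oxygen on C11 lies on the lactone face that carries H7 and H8. In the primed half the quaternary C10' and the ring-fusion carbon C5' are adjacent, C7' is 1,3 to C5', and the C10' methyl, H5' and the C7' substituent all lie on one face. The fragile groups are the acid-labile enol ether, the exocyclic methylene (it can migrate into ring A under acid or metal hydrides), the C5=C6 alkene (open to electrophilic oxidants) and the lactone. The real difficulty is twofold: an enantiopure all-cis decalin with a quaternary centre and no remaining handle in ring B, and the union of two hindered halves at a fully substituted spiro centre of defined configuration. The key step exploits the four-carbon arc C4'(=C15')–C3'–C2'–C1' of ring A: it bridges C5' and C10', which are the β- and α-carbons of an enone with its carbonyl at C9' and its only stereocentre at C7'.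

## Logic of the disconnections

24 to 22. Formal addition of water across C11'=C13' turns the enol ether into the lactol 22. No skeletal bond is cut. The gain is that the most acid-sensitive group appears last and the pyran becomes a ring that closes by itself from an open chain. The forward step must eliminate under non-acidic conditions so that C4'=C15' stays in place; its direction is fixed, because C11' is the only carbon next to C13' that bears hydrogen.

22 to 20 and 17. The lactol is opened at O–C13' to the hydroxy aldehyde 21, and 21 is cut at C13–C12'. This bond lies between two methylene groups and separates the two terpenoid halves cleanly: 20 already holds C11 in its final configuration and 17 holds the complete primed decalin. The forward step needs a C13 radical that adds to C12' of the enal faster than it is reduced, and it must leave three unactivated alkenes and the C11 carbinol untouched.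

20 to 19 to 18. C13–I and then the C11–O bond are removed, leading back through the spiro epoxide 19 to the commercial 18. The gain is that the whole unprimed half, with four stereocentres, is bought. The demand is that oxygen reaches C11 only from the convex face of the cis-fused lactone and only at the electron-poor C11=C13, not at the electron-rich C5=C6; this calls for a nucleophilic oxidant.

17 to 12. Functional groups only are changed: the C13' aldehyde goes back through alcohol 16 to silyl ether 15, and the C9' methylene goes back through xanthate 14 and carbinol 13 to the C9' ketone of 12. The ketone is reintroduced because it is the activating group for the ring construction. The demand is a deoxygenation of a neopentyl position that spares two 1,1-disubstituted alkenes, which points to a radical method and not to strong base or acid.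

12 to 5 and 9. Ring A is opened at C1'–C10' (enolate alkylation, through chloro ketone 11) and at C4'–C5' (conjugate addition, through cuprate 10). One ring, two skeletal bonds and the stereocentres C5' and C10' are removed, and an enone with a single stereocentre remains. The forward step must add trans to the C7' side chain and close ring A cis, and the nucleophile must carry both the future methylene and a leaving group that survives its own generation.

9 to 8 to 6. The C–Li bond is traced to a C–Br bond and this to the terminal alkyne 6. The gain is a tin-free source of the bifunctional reagent. The demand is Markovnikov placement of bromine and a halogen–metal exchange that leaves the primary chloride alone.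

5 to 1. The silyl ether oxygen on the isopropenyl methyl is removed through alcohol 4, acetate 3 and chloride 2 back to 1, which supplies C7' and through it the absolute configuration of the whole primed half. The demand is functionalisation of the electron-rich alkene in the presence of the enone, and a protecting group at the allylic position that an organocopper reagent does not displace.

## Other disconnections considered

Alternative 1: The cut lies inside the unprimed half. C7–C8, C11–C12 and C12–O of alantolactone A1 (identical with 18) are disconnected to the vinylallene aldehyde A2, in which ring A with C4 and C10 is already present. In the forward direction Mo(CO)6 with DMSO would join the aldehyde carbon C8, the inner allene bond C7=C11 and one CO in a hetero-Pauson–Khand reaction. This would close ring B and the lactone together and leave C11=C13 as the exocyclic methylene.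
- In its favour: three bonds and two rings form in one operation, the cis lactone fusion follows from the metallacycle, and no late methylenation is needed.
- Against it here: A1 can be bought, so a multi-step enantioselective synthesis of A2 (quaternary C10, the C4 methyl, a Z-configured exocyclic alkene carrying the allene) would be spent on purchasable material. The facial relation of the new C7/C8 pair to C10 would rest on a remote quaternary centre. Stoichiometric Mo(CO)6 is toxic and releases CO, and the vinylallene could be diverted into a [4+1] carbonylation.
- Comparison: in bonds and rings formed per step this key step is the better one (three bonds and two rings against two bonds and one ring in step 6). On structure it solves a different problem, since it contributes nothing to the primed cis-decalin or to the spiro junction, so step 6 or an equivalent would still be needed. On step economy it lengthens the route. It is worth holding only if unnatural analogues of the unprimed half are wanted.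

Alternative 2: The primed decalin is cut at C5'–C10' and C6'–C7', which leads to the acyclic trienone A4. In A4 a vinyl ketone (C4' carbonyl, C5'=C6') is tethered through C3'–C1' to a diene C10'=C9'–C8'=C7' that is Z at the tether-bearing alkene. In the forward direction Me2AlCl, or a chiral Lewis acid such as (BINOLate)TiCl2, would bring about the intramolecular Diels–Alder reaction to the cis-fused octalone ketal A3.
- In its favour: both carbocycles and all three stereocentres of the primed half (C5', C7', C10') arise in one step, which is better than step 6 in rings and stereocentres per operation. The Z geometry admits only the cis-fused transition state, and the all-cis relation of methyl, H5' and the C7' substituent follows from the diene geometry.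
- Against it here: A4 is achiral, so the absolute configuration would have to come from the catalyst on a trisubstituted Z-diene terminus that forms a quaternary centre; the chosen plan takes it from 1 at no cost. A4 needs a stereodefined Z,E-diene, and Lewis acids may isomerise that diene or open the ketal. After A3 the C8'=C9' alkene must be hydrogenated, the C4' ketone methylenated next to the epimerisable C5', and the masked acetyl group converted into the C11'(=C12')–C13' enal.
- Comparison: the two plans are equal in that each leaves one oxygen to be processed after ring formation (C4' ketone to methylene there, C9' ketone to methylene here). The count to 17 would not be lower than in the chosen plan, and the source of chirality is less secure.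

Alternative 3: The pyran is cut at its ring alkene after moving the enol ether double bond back to the allyl ether position. 24 is traced to the spiro 3,6-dihydro-2H-pyran A5 and this to the diene A6, in which C11 carries a C13-allyl group and an O-allyl ether bearing the decalin on its 2-position. In the forward direction (H2IMes)(PCy3)Cl2Ru=CHPh, the second-generation Grubbs catalyst, would close A6 between the terminal vinyl group and the 1,1-disubstituted alkene. This forms the C11'=C12' ring alkene (locants of 24) of A5, and a ruthenium hydride or comparable isomerisation catalyst would then move it to C11'=C13'.
- In its favour: the ring closure is catalytic and tolerant, needs no radical chain or stoichiometric silane, and its constitution is unambiguous.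
- Equal point: the C11 stereocentre would be set exactly as in the chosen plan (from 19).
- Against it here: A6 requires etherification of a tertiary α-hydroxy lactone with a hindered 2-substituted allyl electrophile. The metathesis must engage one 1,1-disubstituted alkene and ignore the other (C4'=C15'). The isomerisation uses the kind of metal hydride that can also draw C4'=C15' into ring A, and a trisubstituted ring alkene migrates reluctantly.
- Comparison: on mechanism the metathesis is the better ring-forming event. On structure this is an alternative endgame and not a replacement, because A6 would still be built from 16 and therefore from step 6. On step economy it would take about five operations from 16 and 19, against four (steps 11, 13, 14 and 15) in the chosen plan. The chosen plan is preferred because the position of the enol ether is fixed there by constitution and not by a thermodynamic isomerisation.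

Key step: step 6

Remark on the chemistry: primed locants follow eudesmane numbering of the methylene-decalin unit and unprimed locants that of the alantolactone unit. C10' of 11, C9' of 13 and 14, and C11'/C13' of 21 to 23 are expected as epimer mixtures that converge later and are drawn undefined. The silyl ether is kept at C12' of 5 because an allylic ester or halide there would be displaced by the cuprate, and the vinyl donor is made from bromide 8 so that no organotin reagent is needed.

## Route

Step 1
Reactants: 1 (R)-carvone
Product: 2 (R)-10-chlorocarvone
Conditions: Ca(OCl)2, CO2 (s), CH2Cl2/H2O, 0 °C
Reagents that add atoms: calcium hypochlorite, [Ca+2].[O-]Cl.[O-]Cl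
Why: Ene-type allylic chlorination by HOCl (set free from Ca(OCl)2 by CO2): chlorine adds to the terminal carbon of the electron-rich isopropenyl group and a methyl proton is lost, so the 1,1-disubstituted alkene is re-formed with an allylic CH2Cl; the electron-poor enone alkene does not react and C5 is untouched.

Step 2
Reactants: 2 (R)-10-chlorocarvone
Product: 3 (R)-10-acetoxycarvone
Conditions: KOAc, Bu4NI (cat.), DMF, 60 °C
Reagents that add atoms: potassium acetate, CC(=O)[O-].[K+]
Why: SN2 displacement of the primary allylic chloride by acetate with iodide catalysis (an SN2' course gives the same compound); acetate is too weak a base to enolise the ketone or add to the enone.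

Step 3
Reactants: 3 (R)-10-acetoxycarvone
Product: 4 (R)-10-hydroxycarvone
Conditions: K2CO3 (cat.), MeOH, 0 °C → rt
Reagents that add atoms: none
Why: Base-catalysed transesterification of a primary acetate; catalytic carbonate at low temperature keeps reversible methoxide addition to the enone and deconjugation at a minimum.

Step 4
Reactants: 4 (R)-10-hydroxycarvone
Product: 5 silyloxy carvone (5R)-5-[3-(tert-butyldimethylsilyloxy)prop-1-en-2-yl]-2-methylcyclohex-2-en-1-one
Conditions: TBSCl, imidazole, CH2Cl2, rt
Reagents that add atoms: tert-butyldimethylsilyl chloride, CC(C)(C)[Si](C)(C)Cl
Why: Standard imidazole-mediated silylation of a primary allylic alcohol; the silyl ether is not displaced by organocopper reagents and survives KH, hydride and radical conditions.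

Step 5
Reactants: 6 5-chloropent-1-yne
Product: 8 2-bromo-5-chloropent-1-ene, via bromoalkenylborane 7 (not isolated)
Conditions: B-Br-9-BBN, CH2Cl2, 0 °C → rt; AcOH, 0 °C → rt
Reagents that add atoms: B-bromo-9-borabicyclo[3.3.1]nonane, BrB1C2CCCC1CCC2
Why: Haloboration–protonolysis: the bromoborane adds syn and Markovnikov across the terminal alkyne (Br to C2, B to C1) and acetic acid cleaves the alkenyl C–B bond, giving the 2-bromoalk-1-ene; the primary chloride is inert.

Step 6
Reactants: 8 2-bromo-5-chloropent-1-ene; 5 silyloxy carvone
Product: 12 cis-fused methylene decalone (3R,4aS,8aR)-3-[3-(tert-butyldimethylsilyloxy)prop-1-en-2-yl]-8a-methyl-5-methylideneoctahydronaphthalen-1(2H)-one, via vinyllithium 9 (not isolated), via divinylcuprate 10 (not isolated), via chloro ketone 11 (not isolated)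
Conditions: 8, t-BuLi (2 equiv per 8), Et2O, −78 °C; CuBr·SMe2 (0.5 equiv per 9), −78 → −45 °C; 5, Et2O/THF, −78 °C; aq NH4Cl/NH3; crude 11, KH, THF, 0 °C → rt
Reagents that add atoms: none
Why: Bromine–lithium exchange on 8 at −78 °C (the second equivalent of t-BuLi destroys t-BuBr) gives 9 without touching the primary chloride, and two equivalents of 9 with CuBr·SMe2 form the Gilman cuprate 10. Conjugate addition of 10 to enone 5 is an ordinary organocopper 1,4-addition that forms C4'–C5' and closes no ring. As is usual for 5-substituted cyclohexenones, the vinyl group enters axially on the face anti to the pseudoequatorial C7' side chain, so C5' is set trans to C7', the one stereocentre that carvone supplies. The allylic silyl ether is a poor leaving group, so SN2' loss of oxygen should not compete, and delivery from copper avoids 1,2-addition. After work-up, KH turns crude 11 into its potassium enolates, which equilibrate by proton transfer; only the tetrasubstituted C9'–C10' enolate has the tethered chloride within reach. Ring A then closes by a 6-(enolexo)-exo-tet C-alkylation that forms C1'–C10', whereas closure from the C8' enolate would need an eight-membered bridged ring and O-alkylation an eight-membered enol ether. The four-atom tether hangs from C5' and can bring C1' perpendicular to the enolate plane only on the face that already carries the C5'–C4' bond, so C10' is set cis to C5' (methyl cis to H5') by the tether and, being quaternary, cannot epimerise afterwards. The closest known reaction type is the methylenecyclohexane annulation of cyclohexenones with 2-metallated 5-chloropent-1-enes, which delivers the C4'=C15' methylene without an olefination.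

Step 7
Reactants: 12 cis-fused methylene decalone
Product: 13 C9' carbinol
Conditions: NaBH4, MeOH/THF, 0 °C → rt
Reagents that add atoms: none
Why: Hydride reduction of the ketone; the new C9' carbinol centre is removed again in step 9, so either epimer serves, and the isolated alkenes and the silyl ether are inert to NaBH4.

Step 8
Reactants: 13 C9' carbinol
Product: 14 C9' S-methyl xanthate
Conditions: NaH, imidazole (cat.), THF, 0 °C → rt; CS2; MeI
Reagents that add atoms: carbon disulfide, S=C=S; iodomethane, CI
Why: Xanthate formation: the sodium alkoxide adds to CS2 and the dithiocarbonate salt is S-methylated; the alkoxide route is chosen because the neopentyl C9' hydroxyl is hindered.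

Step 9
Reactants: 14 C9' S-methyl xanthate
Product: 15 deoxygenated silyl ether
Conditions: (Me3Si)3SiH, AIBN (cat.), toluene, 90 °C
Reagents that add atoms: none
Why: Barton–McCombie deoxygenation with a silane as chain carrier: the silyl radical adds to C=S, the C9'–O bond fragments to a secondary radical, and this is reduced by Si–H. The radical could reach C4'=C15' or C11'=C12' only by 4-exo or 5-endo closures, which should not compete with hydrogen transfer.

Step 10
Reactants: 15 deoxygenated silyl ether
Product: 16 allylic alcohol
Conditions: Bu4NF, THF, 0 °C → rt
Reagents that add atoms: none
Why: Fluoride-induced desilylation driven by the Si–F bond; no other group in 15 reacts with fluoride.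

Step 11
Reactants: 16 allylic alcohol
Product: 17 enal
Conditions: MnO2, CH2Cl2, rt
Reagents that add atoms: none
Why: MnO2 oxidises the primary allylic alcohol selectively to the 2-substituted acrolein without over-oxidation or alkene migration; 17 is used at once because α-substituted acroleins dimerise on standing.

Step 12
Reactants: 18 alantolactone
Product: 19 11,13-spiro epoxide
Conditions: t-BuOOH (2 equiv), n-BuLi (1.1 equiv), THF, −78 → −20 °C
Reagents that add atoms: tert-butyl hydroperoxide, CC(C)(C)OO
Why: Weitz–Scheffer nucleophilic epoxidation: the lithium peroxide adds to C13 of the electron-poor exocyclic alkene and the lactone enolate closes onto oxygen at C11, while the electron-rich C5=C6 alkene is inert to a nucleophilic oxidant. Ring closure should take place on the convex face of the cis-fused lactone (the side of H7 and H8), which places the C11 oxygen as required in 24.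

Step 13
Reactants: 19 11,13-spiro epoxide
Product: 20 iodohydrin
Conditions: LiI, AcOH, THF, rt
Reagents that add atoms: lithium iodide, [Li+].[I-]
Why: Regioselective SN2 opening of the spiro epoxide by iodide at the unhindered primary C13 under mild acid; the C11–O bond is not broken, so the C11 configuration is retained.

Step 14
Reactants: 20 iodohydrin; 17 enal
Product: 22 lactol, via hydroxy aldehyde 21 (not isolated)
Conditions: 20 (1.5 equiv), (Me3Si)3SiH, AIBN (cat.), toluene, 80 °C, slow addition of silane
Reagents that add atoms: none
Why: Giese reaction: the silyl radical abstracts iodine from 20, the nucleophilic primary C13 radical adds to the terminal C12' of the enal (forming C13–C12'), and the resulting α-formyl radical takes hydrogen from Si–H. The δ-hydroxy aldehyde 21 should close spontaneously to the six-membered lactol 22; the new centres C11' and C13' form as mixtures and are destroyed in step 15, and C11 is not touched.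

Step 15
Reactants: 22 lactol
Product: 24 target CNP0108778.1, via anomeric mesylate 23 (not isolated)
Conditions: MsCl, Et3N, CH2Cl2, 0 °C → rt
Reagents that add atoms: none
Why: Mesylation of the hemiacetal hydroxyl and base-assisted elimination through the oxocarbenium ion (the usual lactol-to-glycal dehydration) give the enol ether. C11' is the only neighbouring carbon with hydrogen, so the double bond can form only at C11'=C13', and the basic medium protects the exocyclic methylene and the product from acid.

## Compound list

1 | (R)-carvone | CC1=CC[C@H](CC1=O)C(C)=C | starting material
2 | (R)-10-chlorocarvone, (5R)-5-(3-chloroprop-1-en-2-yl)-2-methylcyclohex-2-en-1-one | CC1=CC[C@H](CC1=O)C(=C)CCl | intermediate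
3 | (R)-10-acetoxycarvone | CC1=CC[C@H](CC1=O)C(=C)COC(C)=O | intermediate
4 | (R)-10-hydroxycarvone | CC1=CC[C@H](CC1=O)C(=C)CO | intermediate
5 | silyloxy carvone, (5R)-5-[3-(tert-butyldimethylsilyloxy)prop-1-en-2-yl]-2-methylcyclohex-2-en-1-one | CC1=CC[C@H](CC1=O)C(=C)CO[Si](C)(C)C(C)(C)C | intermediate
6 | 5-chloropent-1-yne | C#CCCCCl | starting material
7 | (Z)-B-(2-bromo-5-chloropent-1-enyl)-9-borabicyclo[3.3.1]nonane | Br/C(CCCCl)=C\B1C2CCCC1CCC2 | intermediate
8 | 2-bromo-5-chloropent-1-ene | C=C(Br)CCCCl | intermediate
9 | 5-chloro-2-lithiopent-1-ene | [Li]C(=C)CCCCl | intermediate
10 | lithium bis(5-chloropent-1-en-2-yl)cuprate | [Li+].C=C(CCCCl)[Cu-]C(=C)CCCCl | intermediate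
11 | chloro ketone, conjugate adduct with the 5-chloropent-1-en-2-yl group at C5' trans to the C7' side chain, C10' epimers | C=C(CCCCl)[C@@H]1C[C@@H](C(=C)CO[Si](C)(C)C(C)(C)C)CC(=O)C1C | intermediate
12 | cis-fused methylene decalone, (3R,4aS,8aR)-3-[3-(tert-butyldimethylsilyloxy)prop-1-en-2-yl]-8a-methyl-5-methylideneoctahydronaphthalen-1(2H)-one; C10' methyl, H5' and C7' side chain all cis | C=C1CCC[C@@]2(C)C(=O)C[C@H](C(=C)CO[Si](C)(C)C(C)(C)C)C[C@@H]12 | intermediate
13 | C9' carbinol of 12 (C9' epimers, otherwise as 12) | C=C1CCC[C@@]2(C)C(O)C[C@H](C(=C)CO[Si](C)(C)C(C)(C)C)C[C@@H]12 | intermediate
14 | C9' O-alkyl S-methyl xanthate of 13 | C=C1CCC[C@@]2(C)C(OC(=S)SC)C[C@H](C(=C)CO[Si](C)(C)C(C)(C)C)C[C@@H]12 | intermediate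
15 | deoxygenated silyl ether, cis-fused 4'(15'),11'(12')-eudesmadien-13'-ol TBS ether with C10' methyl, H5' and C7' side chain cis | C=C1CCC[C@@]2(C)CC[C@H](C(=C)CO[Si](C)(C)C(C)(C)C)C[C@@H]12 | intermediate
16 | allylic alcohol, 2-(decalin-7'-yl)prop-2-en-1-ol with the configuration of 15 | C=C1CCC[C@@]2(C)CC[C@H](C(=C)CO)C[C@@H]12 | intermediate
17 | enal, 2-(decalin-7'-yl)acrolein with the configuration of 15 | C=C1CCC[C@@]2(C)CC[C@H](C(=C)C=O)C[C@@H]12 | intermediate
18 | alantolactone | C=C1C(=O)O[C@@H]2C[C@@]3(C)CCC[C@H](C)C3=C[C@@H]21 | starting material
19 | 11,13-epoxy-11,13-dihydroalantolactone, epoxide oxygen on the H7/H8 face | C1O[C@]12C(=O)O[C@@H]3C[C@@]4(C)CCC[C@H](C)C4=C[C@H]23 | intermediate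
20 | iodohydrin, 11-hydroxy-13-iodo-11,13-dihydroalantolactone, hydroxyl on the H7/H8 face | O[C@@]1(CI)C(=O)O[C@@H]2C[C@@]3(C)CCC[C@H](C)C3=C[C@@H]21 | intermediate
21 | δ-hydroxy aldehyde, C13–C12' coupled product (C11' epimers) | C=C1CCC[C@@]2(C)CC[C@H](C(C=O)CC[C@]3(O)C(=O)O[C@@H]4C[C@@]5(C)CCC[C@H](C)C5=C[C@@H]43)C[C@@H]12 | intermediate
22 | lactol, spiro 2-hydroxytetrahydropyran (C11' and C13' epimers) | C=C1CCC[C@@]2(C)CC[C@H](C3CC[C@]4(OC3O)C(=O)O[C@@H]3C[C@@]5(C)CCC[C@H](C)C5=C[C@@H]34)C[C@@H]12 | intermediate
23 | anomeric mesylate of 22 | C=C1CCC[C@@]2(C)CC[C@H](C3CC[C@]4(OC3OS(C)(=O)=O)C(=O)O[C@@H]3C[C@@]5(C)CCC[C@H](C)C5=C[C@@H]34)C[C@@H]12 | intermediate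
24 | CNP0108778.1, spiro 3,4-dihydro-2H-pyran dimer | C=C1CCC[C@@]2(C)CC[C@H](C3=CO[C@@]4(CC3)C(=O)O[C@@H]3C[C@@]5(C)CCC[C@H](C)C5=C[C@@H]34)C[C@@H]12 | target

## Step count and risks

Total step count: 15. Longest linear sequence: 12 steps (steps 1, 2, 3, 4, 6, 7, 8, 9, 10, 11, 14, 15).

Step 6 (key step). The most likely failure is in the second half: proton transfer may leave part of the material as the unproductive C8' enolate, and intermolecular aldol condensation of 11 under KH or loss of the vinyllithium by warming before transmetallation can erode the conversion. The fallback separates conjugate addition from enolate generation. It sets out from 5 and 10, with chlorotrimethylsilane present during the addition so that the copper enolate is trapped as the trimethylsilyl enol ether F1. F1 is purified and then cleaved with MeLi in THF/DMPU, which releases the C9'–C10' lithium enolate regiospecifically with no free ketone present. Cyclisation then returns to the route at 12.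

Step 14. The primary C13 radical may be reduced before it adds, the enal may oligomerise under radical conditions, or 17 may self-dimerise at the reaction temperature. The fallback abandons the radical union for a thermal hetero-Diels–Alder reaction. It sets out from 17 and 18 (18 in excess, concentrated in toluene with a radical inhibitor, 110–130 °C), in which 17 acts as the 1-oxadiene and the exocyclic alkene of 18 as the dienophile. The regiochemistry is that of acrolein dimerisation (oxygen to C11, C12' to C13) and approach should be from the convex lactone face. It returns to the route directly at 24; no new compound is made on this path (entry F0), and steps 12, 13 and 15 would then be unnecessary.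

Step 12. Competing base-induced migration of the exocyclic alkene into conjugation (removal of the doubly activated H7), attack of the peroxide at the lactone carbonyl, or insufficient facial control in the ring closure could lower the yield or the purity at C11. The fallback uses an electrophilic oxidant and a different leaving-group strategy. It sets out from 18 by catalytic OsO4 with N-methylmorpholine N-oxide, which should dihydroxylate the accessible exocyclic alkene from the convex face to the 11,13-diol F2. Selective iodination of the primary hydroxyl of F2 (I2, PPh3, imidazole) returns to the route at 20.

Step 15. The open-chain tautomer 21 may react instead of the lactol (enolisation or aldol chemistry), and any acid formed during work-up may hydrate the enol ether or move the exocyclic methylene. The fallback sets out from 22 and first fixes the ring as the methyl acetal F3 (MeOH, pyridinium p-toluenesulfonate). F3 is then converted into the enol ether by trimethylsilyl triflate with diisopropylethylamine, an acetal-to-enol-ether elimination in a strictly aprotic medium, which returns to the route at 24.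

Step 9 (with step 8). Thioacylation of the neopentyl C9' carbinol may be slow, and on heating the xanthate may undergo Chugaev-type syn-elimination to a C8'=C9' alkene in competition with the radical chain. The fallback avoids the alcohol altogether. It sets out from 12, which is condensed with p-toluenesulfonyl hydrazide to the tosylhydrazone F4. F4 is reduced with catecholborane and then treated with sodium acetate, so that the diazene loses dinitrogen, which returns to the route at 15.

## Further compounds

F1 | step 6 | trimethylsilyl enol ether of the conjugate adduct (C9'–C10' enol ether) | C=C(CCCCl)[C@@H]1C[C@@H](C(=C)CO[Si](C)(C)C(C)(C)C)CC(O[Si](C)(C)C)=C1C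
F0 | step 14 | none | none
F2 | step 12 | 11,13-dihydroxy-11,13-dihydroalantolactone | O[C@@]1(CO)C(=O)O[C@@H]2C[C@@]3(C)CCC[C@H](C)C3=C[C@@H]21
F3 | step 15 | methyl acetal of lactol 22 | C=C1CCC[C@@]2(C)CC[C@H](C3CC[C@]4(OC3OC)C(=O)O[C@@H]3C[C@@]5(C)CCC[C@H](C)C5=C[C@@H]34)C[C@@H]12
F4 | step 9 | p-toluenesulfonylhydrazone of 12 | C=C1CCC[C@@]2(C)C(=NNS(=O)(=O)c3ccc(C)cc3)C[C@H](C(=C)CO[Si](C)(C)C(C)(C)C)C[C@@H]12
A1 | alternative 1 | alantolactone | C=C1C(=O)O[C@@H]2C[C@@]3(C)CCC[C@H](C)C3=C[C@@H]21
A2 | alternative 1 | vinylallene aldehyde | O=CC[C@@]1(C)CCC[C@H](C)/C1=C/C=C=C
A3 | alternative 2 | cis-fused octalone ketal | O=C1CCC[C@@]2(C)C=C[C@H](C3(C)OCCO3)C[C@@H]12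
A4 | alternative 2 | (7Z,9E)-7-methyl-10-(2-methyl-1,3-dioxolan-2-yl)deca-1,7,9-trien-3-one | C=CC(=O)CCC/C(C)=C\C=C\C1(C)OCCO1
A5 | alternative 3 | spiro 3,6-dihydro-2H-pyran | C=C1CCC[C@@]2(C)CC[C@H](C3=CC[C@]4(OC3)C(=O)O[C@@H]5C[C@@]6(C)CCC[C@H](C)C6=C[C@@H]54)C[C@@H]12
A6 | alternative 3 | metathesis diene, 13-vinyl 11-O-(2-decalinylallyl) ether | C=C1CCC[C@@]2(C)CC[C@H](C(=C)CO[C@@]3(CC=C)C(=O)O[C@@H]4C[C@@]5(C)CCC[C@H](C)C5=C[C@@H]43)C[C@@H]12
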